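## Analysis of the target

CNP0077535.2 (35) is a germacranolide. With the usual numbering the ten-membered carbocycle is C1–C10, a trans-fused α-methylene-γ-butyrolactone spans C6–C7 (O6–C12, C11=C13), C14 is a methyl ester on the C1=C10 double bond and C15 is the methyl group on C4. The ring carries a cis epoxide at C2–C3, a trans epoxide at C4–C5, a (2S,3S)-epoxyangelate on O8 and an acetate on O9. The eight ring stereocentres are contiguous (2R,3R,4S,5R,6S,7R,8S,9S). Read along the chain, O5/O6 are threo, C5 and C8 are trans on the lactone, C11 and O8 are anti, O8 and O9 are syn, and the two epoxide oxygens are anti across C3–C4. In the C1=C10 enoate, C2 and C9 are cis in the ring (E by the sequence rule, because C14 outranks C9). The molecule is acid- and base-labile: a bis-epoxide allylic to an enoate, a Michael-accepting methylene lactone, esters that can migrate between O8 and O9, and a lactone that can move from O6 to O8. The difficulty is to close a strained, densely oxygenated medium ring without later redox steps that such a ring would not take selectively. The strategy rests on the C2–C3 epoxide: because it is cis, its parent is a Z olefin C2=C3 inside the ring, between the C1=C10 enoate and the C4–C5 epoxide. Cutting that olefin leaves two vinyl termini, one on C1 of a dienoate and one on C4 of an epoxide.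

## Retrosynthetic reasoning

35 ⇒ 34. The two C–O bonds of the 2,3-epoxide are removed last. C2=C3 of 34 is the only olefin that is neither an enoate α,β-bond nor the lactone methylene, so an electrophilic oxygen donor should find it, and the folded ring exposes one face. Nothing else has to change after ring closure.

34 ⇒ 33. The C2=C3 bond is cut by olefin metathesis. This is the only ring bond whose scission leaves every stereocentre, both esters, the lactone and the 4,5-epoxide untouched in an open chain. The forward reaction must join two monosubstituted vinyl groups with Z geometry and ignore the C11=C13 and C1=C10 olefins.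

33 ⇒ 32 ⇒ 27 + 31. Removing the O9 acetyl group exposes carbinol 32, and the C9–C10 bond is then cut between aldehyde 27 and alkenyl iodide 31. This attaches the whole dienoate in one step with its geometry fixed beforehand; the forward coupling has to set C9.

31 ⇒ 28 + 29. The C1=C10 bond of the iodide is a Wittig bond between iodinated ylide 30 (from 28) and enal 29. A stabilised ylide places the ester trans to the vinyl group, which is the geometry the ring needs.

27 ⇒ 26 ⇒ 23. The C9 aldehyde is the ozonolysis product of a C9=C(CH3)2 olefin. A trisubstituted olefin is chosen so that it can be cleaved in the presence of the vinyl epoxide and the methylene lactone. The C11=C13 methylene is traced to the saturated lactone 23 by Mannich methylenation, done before any aldehyde or dienoate is present.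

23 ⇒ 16 + 21. The O8–acyl bond is cut. The hindered epoxyangelate goes on first, so the later O9 acetate cannot be displaced by it and no protecting group is needed on O8. Acid 21 comes from 17 through 18 and 19, with the epoxide set by reagent control and the carbinol then oxidised.

16 ⇒ 15 ⇒ 14 ⇒ 12. C8 is traced to ketone 15 because hydride addition under Felkin–Anh control gives the O8/C11 anti relationship, whereas carbon addition to a C8 aldehyde would give the epimer. The C8–C9 bond is then an acylation of a 2-methylpropenyl nucleophile by amide 14, itself made from acid 12.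

12 ⇒ 10 ⇒ 8 + 5. The C6–C7 bond is an auxiliary-controlled syn aldol between the succinate imide 8 (from 6 and 7) and epoxy aldehyde 5. The syn adduct 9 lactonises to the trans lactone, C6–OH is the only hydroxyl present at that point so the lactone position is not in doubt, and the imide carbon becomes C8.

5 ⇒ 4 ⇒ 3 ⇒ 2 ⇒ 1. The trans 4,5-epoxide with its quaternary C4 is the asymmetric epoxidation product of the (E)-dienol 3, reached from the C5 aldehyde ester 1 by methylenation and reduction. The vinyl group needed for the key step is thus present from the second step.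

## Alternatives that were turned down

Alternative 1: The ten-membered ring is unzipped from a trans-fused bicyclo[4.4.0] skeleton across C4–C9. In the forward key step potassium tert-butoxide forms a C9 alkoxide that expels an antiperiplanar equatorial C5 sulfonate; the C4–C9 bond breaks and trienone A1 appears with its C9 ketone and (E)-C4=C5 bond. In its favour, a six-membered-ring precursor is easy to build, the fragmentation has no entropic penalty and no oligomer problem, and the olefin geometry is dictated stereoelectronically. On certainty of ring formation it is stronger than a metathesis closure. Against it for this target, A1 still lacks the lactone (C12 is a silyl ether), the C9 stereocentre (a ketone), both epoxides and both acyl groups. Two epoxidations would have to discriminate among three ring olefins and the C11=C13 methylene, and a (Z,Z,E)-trienone of this kind is prone to transannular and Cope-type reactions. The chosen route offers in exchange that every stereocentre and ester is in place before the ring exists and only one oxygen atom is added afterwards.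

Alternative 2: The C9–O and C2–O bonds are disconnected together. Forward, singlet oxygen adds across C9 and C2 of a ring diene C9=C10–C1=C2 and gives endoperoxide A2, moving the double bond to C1=C10. It sets the C9 oxygen and a C2 oxygen in one suprafacial event, which is stronger than the chosen route's ligand-controlled coupling at C9. It does not build the ring, however, so a macrocyclisation is still needed. The ester-bearing diene is electron-poor and slow towards singlet oxygen, and ene reaction at C8–H or C3–H competes. A2 then needs O–O cleavage, differentiation of two secondary hydroxyls and an inverting closure from C2–O onto C3 to reach the cis epoxide, all on a bis-allylic epoxide. The chosen route makes the ring and the C2=C3 bond in the same step and needs one epoxidation.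

Alternative 3: The C2=C3 and C4=C5 bonds are traced to a cyclobutene fused cis to an eight-membered ring. Forward, heating opens the cyclobutene conrotatorily and gives trienolide A3 with Z-C2=C3 and E-C4=C5 by ring expansion. Orbital symmetry fixes both geometries, which is at least as firm as the strain argument used for the metathesis, and no high dilution is needed. The bicyclo[6.2.0] precursor with five stereocentres is hard to reach, though. The temperature needed for opening is in the range where the 1(10),4-diene of A3 undergoes Cope rearrangement. A3 still needs two selective epoxidations and an exchange of the O8 silyl group for the epoxyangelate. The chosen route runs at 40 °C and carries the 4,5-epoxide, which also blocks the Cope pathway, into the cyclisation.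

Key step: step 20

Assumption: in step 18 the (4S)-sulfonamide ligand is taken as the antipode whose chromium complex delivers the alkenyl group to the aldehyde face that gives the 9S carbinol; if the sense is the reverse, the (4R)-ligand is used and nothing else changes.

## Route

Step 1
Reactants: 1 ethyl (2E)-3-methyl-4-oxobut-2-enoate
Product: 2 ethyl (2E)-3-methylpenta-2,4-dienoate
Conditions: Ph3PCH3Br, KN(SiMe3)2, THF, −78 → 0 °C
Reagents that add atoms: methyltriphenylphosphonium bromide, C[P+](c1ccccc1)(c1ccccc1)c1ccccc1.[Br-]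
Why: Wittig methylenation; the unstabilised ylide attacks the formyl group much faster than the conjugated ester and leaves the (E)-olefin untouched.

Step 2
Reactants: 2 ethyl (2E)-3-methylpenta-2,4-dienoate
Product: 3 (2E)-3-methylpenta-2,4-dien-1-ol
Conditions: i-Bu2AlH (2.2 equiv), CH2Cl2, −78 °C; aq. KNa tartrate
Reagents that add atoms: none
Why: Aluminium hydride 1,2-reduction of the conjugated ester to the allylic alcohol; the diene is not reduced at −78 °C.

Step 3
Reactants: 3 (2E)-3-methylpenta-2,4-dien-1-ol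
Product: 4 [(2R,3R)-3-ethenyl-3-methyloxiran-2-yl]methanol
Conditions: Ti(Oi-Pr)4 (10 mol%), D-(−)-diethyl tartrate (12 mol%), t-BuOOH, 4 Å sieves, CH2Cl2, −20 °C
Reagents that add atoms: tert-butyl hydroperoxide, CC(C)(C)OO
Why: Sharpless asymmetric epoxidation; the titanium tartrate binds the primary allylic alcohol and epoxidises only its own olefin. D-(−)-tartrate gives the (2R,3R)-epoxide, the same sense in which it converts (E)-3-substituted allylic alcohols such as geraniol; this sets C4 and C5.

Step 4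
Reactants: 4 [(2R,3R)-3-ethenyl-3-methyloxiran-2-yl]methanol
Product: 5 (2S,3R)-3-ethenyl-3-methyloxirane-2-carbaldehyde
Conditions: Dess–Martin periodinane, pyridine, CH2Cl2, 0 °C; used crude
Reagents that add atoms: none
Why: Dess–Martin oxidation under buffered, non-acidic conditions keeps the tertiary allylic epoxide closed; the descriptor at C2 changes only because the formyl group outranks C3.

Step 5
Reactants: 6 (4S)-4-benzyl-1,3-oxazolidin-2-one; 7 methyl 4-chloro-4-oxobutanoate
Product: 8 methyl 4-[(4S)-4-benzyl-2-oxo-1,3-oxazolidin-3-yl]-4-oxobutanoate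
Conditions: n-BuLi, THF, −78 °C; then 7, −78 → 0 °C
Reagents that add atoms: none
Why: N-acylation of the lithiated oxazolidinone by the acid chloride, which is far more electrophilic than the methyl ester.

Step 6
Reactants: 8 methyl 4-[(4S)-4-benzyl-2-oxo-1,3-oxazolidin-3-yl]-4-oxobutanoate; 5 (2S,3R)-3-ethenyl-3-methyloxirane-2-carbaldehyde
Product: 10 (4S)-4-benzyl-3-{[(2S,3S)-2-[(2R,3R)-3-ethenyl-3-methyloxiran-2-yl]-5-oxooxolan-3-yl]carbonyl}-1,3-oxazolidin-2-one, via hydroxy ester 9 (not isolated)
Conditions: Bu2BOTf, i-Pr2NEt, CH2Cl2, −78 → 0 °C; 5, −78 → −10 °C; pH 7 buffer, MeOH, 30% H2O2, 0 °C; then 2-hydroxypyridine (cat.), toluene, 50 °C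
Reagents that add atoms: none
Why: Evans syn-aldol: the imide, not the ester, is enolised to the Z-boron enolate, and the chair transition state on the face away from the benzyl group gives syn adduct 9 with C6 and C7 as in the target, overriding the weak bias of the epoxy aldehyde. The γ-hydroxy ester then closes to the trans lactone under neutral bifunctional catalysis.

Step 7
Reactants: 10 (4S)-4-benzyl-3-{[(2S,3S)-2-[(2R,3R)-3-ethenyl-3-methyloxiran-2-yl]-5-oxooxolan-3-yl]carbonyl}-1,3-oxazolidin-2-one
Product: 12 (2S,3S)-2-[(2R,3R)-3-ethenyl-3-methyloxiran-2-yl]-5-oxooxolane-3-carboxylic acid, via peroxy acid 11 (not isolated)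
Conditions: LiOH·H2O, 30% H2O2, THF/H2O 3:1, 0 °C; aq. Na2SO3; 0.5 M HCl to pH 4, 0 °C
Reagents that add atoms: hydrogen peroxide (as LiOOH), OO
Why: Hydroperoxide cleaves the exocyclic imide carbonyl selectively and sulfite reduces peroxy acid 11. Any lactone opened by hydroxide recloses on acidification because O6 is the only hydroxyl, and the trans arrangement keeps the carboxyl away from the epoxide.

Step 8
Reactants: 12 (2S,3S)-2-[(2R,3R)-3-ethenyl-3-methyloxiran-2-yl]-5-oxooxolane-3-carboxylic acid
Product: 14 (2S,3S)-2-[(2R,3R)-3-ethenyl-3-methyloxiran-2-yl]-N-methoxy-N-methyl-5-oxooxolane-3-carboxamide, via acyl imidazolide 13 (not isolated)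
Conditions: 1,1'-carbonyldiimidazole, CH2Cl2, 0 °C → rt; MeNH(OMe)·HCl, rt
Reagents that add atoms: N,O-dimethylhydroxylamine hydrochloride, CNOC.Cl
Why: Weinreb amide formation by carbonyldiimidazole activation and aminolysis under near-neutral conditions that the epoxide and lactone tolerate.

Step 9
Reactants: 14 (2S,3S)-2-[(2R,3R)-3-ethenyl-3-methyloxiran-2-yl]-N-methoxy-N-methyl-5-oxooxolane-3-carboxamide
Product: 15 (4S,5S)-5-[(2R,3R)-3-ethenyl-3-methyloxiran-2-yl]-4-(3-methylbut-2-enoyl)oxolan-2-one
Conditions: (CH3)2C=CHMgBr (1.5 equiv), THF, −78 → −20 °C; aq. NH4Cl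
Reagents that add atoms: (2-methylprop-1-en-1-yl)magnesium bromide, CC(C)=C[Mg]Br
Why: Weinreb ketone synthesis; the chelated tetrahedral intermediate stops at the ketone stage, and at low temperature the amide reacts before the lactone. The ketone is released only on neutral quench, so the β-acyloxy ketone is not exposed to base.

Step 10
Reactants: 15 (4S,5S)-5-[(2R,3R)-3-ethenyl-3-methyloxiran-2-yl]-4-(3-methylbut-2-enoyl)oxolan-2-one
Product: 16 (4R,5S)-5-[(2R,3R)-3-ethenyl-3-methyloxiran-2-yl]-4-[(1R)-1-hydroxy-3-methylbut-2-en-1-yl]oxolan-2-one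
Conditions: Li[HB(s-Bu)3], THF, −78 °C; pH 7 buffer, 30% H2O2, 0 °C
Reagents that add atoms: none
Why: Felkin–Anh-controlled ketone reduction: the bulky borohydride attacks C8 anti to the C7–C6 bond with C11 on the carbonyl-oxygen side, which places O8 anti to C11 as in the target. The β,β-disubstituted enone is reduced 1,2.

Step 11
Reactants: 17 angelic acid, (2Z)-2-methylbut-2-enoic acid
Product: 18 (2Z)-2-methylbut-2-en-1-ol
Conditions: LiAlH4, Et2O, 0 °C → rt; H2O, aq. NaOH
Reagents that add atoms: none
Why: LiAlH4 reduces the carboxylic acid to the primary alcohol and does not touch or isomerise the isolated trisubstituted Z-olefin.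

Step 12
Reactants: 18 (2Z)-2-methylbut-2-en-1-ol
Product: 19 [(2R,3S)-2,3-dimethyloxiran-2-yl]methanol
Conditions: Ti(Oi-Pr)4 (10 mol%), D-(−)-diethyl tartrate (12 mol%), t-BuOOH, 4 Å sieves, CH2Cl2, −20 °C
Reagents that add atoms: tert-butyl hydroperoxide, CC(C)(C)OO
Why: Sharpless asymmetric epoxidation; D-(−)-tartrate attacks the same olefin face as in step 3, which for this Z-trisubstituted alcohol gives the (2R,3S)-epoxide with the two methyl groups trans.

Step 13
Reactants: 19 [(2R,3S)-2,3-dimethyloxiran-2-yl]methanol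
Product: 21 (2S,3S)-2,3-dimethyloxirane-2-carboxylic acid, via epoxy aldehyde 20 (not isolated)
Conditions: RuCl3·xH2O (2 mol%), NaIO4, MeCN/EtOAc/H2O, 0 °C → rt
Reagents that add atoms: water, O; sodium periodate (terminal oxidant), [Na+].[O-]I(=O)(=O)=O
Why: Ruthenium tetroxide made in situ oxidises the primary alcohol through aldehyde 20 and its hydrate to the glycidic acid without opening the epoxide; the descriptor at C2 changes only by priority.

Step 14
Reactants: 21 (2S,3S)-2,3-dimethyloxirane-2-carboxylic acid; 16 (4R,5S)-5-[(2R,3R)-3-ethenyl-3-methyloxiran-2-yl]-4-[(1R)-1-hydroxy-3-methylbut-2-en-1-yl]oxolan-2-one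
Product: 23 (1R)-1-[(2S,3R)-2-[(2R,3R)-3-ethenyl-3-methyloxiran-2-yl]-5-oxooxolan-3-yl]-3-methylbut-2-en-1-yl (2S,3S)-2,3-dimethyloxirane-2-carboxylate, via mixed anhydride 22 (not isolated)
Conditions: 21, 2,4,6-Cl3C6H2COCl, Et3N, toluene, rt; then 16, DMAP, toluene, rt → 40 °C
Reagents that add atoms: none
Why: Yamaguchi esterification; DMAP attacks the aliphatic carbonyl of mixed anhydride 22 because the aroyl carbonyl is shielded by its ortho chlorines, and the alcohol is acylated with retention at C8. The trans 6,12-lactone is the more stable lactone, so acylation occurs at O8.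

Step 15
Reactants: 23 (1R)-1-[(2S,3R)-2-[(2R,3R)-3-ethenyl-3-methyloxiran-2-yl]-5-oxooxolan-3-yl]-3-methylbut-2-en-1-yl (2S,3S)-2,3-dimethyloxirane-2-carboxylate
Product: 26 (1R)-1-[(2S,3R)-2-[(2R,3R)-3-ethenyl-3-methyloxiran-2-yl]-4-methylidene-5-oxooxolan-3-yl]-3-methylbut-2-en-1-yl (2S,3S)-2,3-dimethyloxirane-2-carboxylate, via Mannich base 24 (not isolated), via trimethylammonium iodide 25 (not isolated)
Conditions: LiN(i-Pr)2 (1.1 equiv), THF, −78 °C; Me2N=CH2 I, −78 → 0 °C; MeI, CH2Cl2, rt; aq. NaHCO3, rt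
Reagents that add atoms: N,N-dimethylmethaniminium iodide, C=[N+](C)C.[I-]
Why: α-Methylenation of the lactone by enolate Mannich reaction, quaternisation and E1cB loss of trimethylamine. The lactone CH2 is the only acidic site, since the epoxyangelate has no α-hydrogen.

Step 16
Reactants: 26 (1R)-1-[(2S,3R)-2-[(2R,3R)-3-ethenyl-3-methyloxiran-2-yl]-4-methylidene-5-oxooxolan-3-yl]-3-methylbut-2-en-1-yl (2S,3S)-2,3-dimethyloxirane-2-carboxylate
Product: 27 (1S)-1-[(2S,3S)-2-[(2R,3R)-3-ethenyl-3-methyloxiran-2-yl]-4-methylidene-5-oxooxolan-3-yl]-2-oxoethyl (2S,3S)-2,3-dimethyloxirane-2-carboxylate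
Conditions: O3 (1.0 equiv, Sudan Red 7B end point), pyridine, CH2Cl2, −78 °C
Reagents that add atoms: ozone, [O-][O+]=O
Why: Ozonolysis; electrophilic ozone takes the trisubstituted C9=C(CH3)2 olefin in preference to the monosubstituted vinyl group on the epoxide and the electron-poor lactone methylene. Pyridine turns the carbonyl oxide directly into the aldehyde.

Step 17
Reactants: 28 methyl (triphenyl-λ5-phosphanylidene)acetate; 29 acrolein
Product: 31 methyl (2Z)-2-iodopenta-2,4-dienoate, via iodo ylide 30 (not isolated)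
Conditions: N-iodosuccinimide, CH2Cl2, −20 °C; then 29, −20 °C → rt
Reagents that add atoms: N-iodosuccinimide, O=C1CCC(=O)N1I
Why: Halo-Wittig sequence: iodination of the stabilised ylide gives 30, and its Wittig reaction with the enal places the ester trans to the new vinyl substituent, so iodine and vinyl group are cis (Z).

Step 18
Reactants: 27 (1S)-1-[(2S,3S)-2-[(2R,3R)-3-ethenyl-3-methyloxiran-2-yl]-4-methylidene-5-oxooxolan-3-yl]-2-oxoethyl (2S,3S)-2,3-dimethyloxirane-2-carboxylate; 31 methyl (2Z)-2-iodopenta-2,4-dienoate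
Product: 32 methyl (2E)-2-[(1S,2S)-2-{[(2S,3S)-2,3-dimethyloxirane-2-carbonyl]oxy}-2-[(2S,3R)-2-[(2R,3R)-3-ethenyl-3-methyloxiran-2-yl]-4-methylidene-5-oxooxolan-3-yl]-1-hydroxyethyl]penta-2,4-dienoate
Conditions: CrCl2 (4 equiv), N-{2-[(4S)-4-isopropyl-4,5-dihydro-1,3-oxazol-2-yl]-6-methylphenyl}methanesulfonamide (4.4 equiv), Et3N (4.4 equiv), THF, rt; NiCl2 (10 mol%), 31 (2 equiv), 27, rt
Reagents that add atoms: none
Why: Nozaki–Hiyama–Kishi coupling: zerovalent nickel inserts into the C–I bond, the alkenyl group passes to trivalent chromium and adds to the aldehyde with retention of olefin geometry, so C9 ends up cis to C2. The polar Felkin–Anh bias of the α-acyloxy aldehyde favours the 8,9-anti carbinol, so the face is set by the chromium-bound chiral sulfonamide (reagent control), giving the 9S alcohol.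

Step 19
Reactants: 32 methyl (2E)-2-[(1S,2S)-2-{[(2S,3S)-2,3-dimethyloxirane-2-carbonyl]oxy}-2-[(2S,3R)-2-[(2R,3R)-3-ethenyl-3-methyloxiran-2-yl]-4-methylidene-5-oxooxolan-3-yl]-1-hydroxyethyl]penta-2,4-dienoate
Product: 33 methyl (2E)-2-[(1S,2S)-1-(acetyloxy)-2-{[(2S,3S)-2,3-dimethyloxirane-2-carbonyl]oxy}-2-[(2S,3R)-2-[(2R,3R)-3-ethenyl-3-methyloxiran-2-yl]-4-methylidene-5-oxooxolan-3-yl]ethyl]penta-2,4-dienoate
Conditions: Ac2O, pyridine, DMAP (cat.), CH2Cl2, 0 °C
Reagents that add atoms: acetic anhydride, CC(=O)OC(C)=O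
Why: DMAP-catalysed acetylation of the secondary allylic alcohol; it is faster than migration of the hindered O8 ester.

Step 20
Reactants: 33 methyl (2E)-2-[(1S,2S)-1-(acetyloxy)-2-{[(2S,3S)-2,3-dimethyloxirane-2-carbonyl]oxy}-2-[(2S,3R)-2-[(2R,3R)-3-ethenyl-3-methyloxiran-2-yl]-4-methylidene-5-oxooxolan-3-yl]ethyl]penta-2,4-dienoate
Product: 34 methyl (1(10)E,2Z,4R,5R,6S,7R,8S,9S)-9-acetoxy-8-{[(2S,3S)-2,3-dimethyloxirane-2-carbonyl]oxy}-4,5-epoxygermacra-1(10),2,11(13)-trien-12,6-olid-14-oate (germacrane numbering; the 2,3-deoxy target)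
Conditions: (H2IMes)(PCy3)Cl2Ru=CHPh (second-generation Grubbs catalyst, 10 mol% in portions), CH2Cl2 (0.5 mM), 40 °C, argon sparge
Reagents that add atoms: none
Why: Ring-closing olefin metathesis: the ruthenium benzylidene exchanges onto one of the two monosubstituted vinyl groups (the C3 vinyl on the epoxide or the C2 terminus of the dienoate), [2+2] cycloaddition with the other gives a ruthenacyclobutane, and cycloreversion releases ethene and the C2=C3 bond. The closest known reaction type is ring-closing metathesis of a vinyl epoxide with a 1,3-diene terminus to a medium-ring cis olefin. The one ring closed is the ten-membered carbocycle, formed by joining the chain termini C2 and C3 through the new double bond. No stereocentre is created; the only new stereo-element is the C2=C3 geometry, set by ring strain, since a trans C2=C3 bond next to the ring-cis C1=C10 enoate and the trans epoxide would be far higher in energy in a ten-membered ring. The step needs site selectivity, cyclisation over oligomerisation and Z geometry. The C11=C13 methylene is 1,1-disubstituted and electron-poor and the C1=C10 enoate is trisubstituted, so both are slow partners. A six-membered closure between C3 and C11 is impossible because C3 and C6 are trans on the epoxide. The trans lactone and the ring-cis enoate bend the chain so the termini meet, and high dilution with ethene removal favours the intramolecular path.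

Step 21
Reactants: 34 methyl (1(10)E,2Z,4R,5R,6S,7R,8S,9S)-9-acetoxy-8-{[(2S,3S)-2,3-dimethyloxirane-2-carbonyl]oxy}-4,5-epoxygermacra-1(10),2,11(13)-trien-12,6-olid-14-oate
Product: 35 methyl (1(10)E,2R,3R,4S,5R,6S,7R,8S,9S)-9-acetoxy-8-{[(2S,3S)-2,3-dimethyloxirane-2-carbonyl]oxy}-2,3:4,5-diepoxygermacra-1(10),11(13)-dien-12,6-olid-14-oate (CNP0077535.2)
Conditions: dimethyldioxirane (1.2 equiv, in acetone), CH2Cl2, −20 → 0 °C
Reagents that add atoms: dimethyldioxirane, CC1(C)OO1
Why: Electrophilic epoxidation under neutral conditions; the cis C2=C3 bond is the only olefin that is not an enoate α,β-bond or the lactone methylene. In the folded ring its exposed face is the one that gives the 2R,3R epoxide.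

## Compound list

1 | ethyl (2E)-3-methyl-4-oxobut-2-enoate | CCOC(=O)/C=C(\C)C=O | starting material
2 | ethyl (2E)-3-methylpenta-2,4-dienoate | CCOC(=O)/C=C(\C)C=C | intermediate
3 | (2E)-3-methylpenta-2,4-dien-1-ol | OC/C=C(\C)C=C | intermediate
4 | [(2R,3R)-3-ethenyl-3-methyloxiran-2-yl]methanol | OC[C@H]1O[C@]1(C)C=C | intermediate
5 | (2S,3R)-3-ethenyl-3-methyloxirane-2-carbaldehyde | O=C[C@H]1O[C@]1(C)C=C | intermediate
6 | (4S)-4-benzyl-1,3-oxazolidin-2-one | O=C1N[C@@H](Cc2ccccc2)CO1 | starting material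
7 | methyl 4-chloro-4-oxobutanoate | COC(=O)CCC(Cl)=O | starting material
8 | methyl 4-[(4S)-4-benzyl-2-oxo-1,3-oxazolidin-3-yl]-4-oxobutanoate | COC(=O)CCC(=O)N1[C@@H](Cc2ccccc2)COC1=O | intermediate
9 | methyl (3S,4S)-3-{[(4S)-4-benzyl-2-oxo-1,3-oxazolidin-3-yl]carbonyl}-4-[(2R,3R)-3-ethenyl-3-methyloxiran-2-yl]-4-hydroxybutanoate | O=C(N1[C@@H](Cc2ccccc2)COC1=O)[C@@H](CC(=O)OC)[C@H](O)[C@H]1O[C@]1(C)C=C | intermediate
10 | (4S)-4-benzyl-3-{[(2S,3S)-2-[(2R,3R)-3-ethenyl-3-methyloxiran-2-yl]-5-oxooxolan-3-yl]carbonyl}-1,3-oxazolidin-2-one | O=C1C[C@H](C(=O)N2[C@@H](Cc3ccccc3)COC2=O)[C@@H]([C@H]4O[C@]4(C)C=C)O1 | intermediate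
11 | (2S,3S)-2-[(2R,3R)-3-ethenyl-3-methyloxiran-2-yl]-5-oxooxolane-3-carboperoxoic acid | O=C1C[C@H](C(=O)OO)[C@@H]([C@H]2O[C@]2(C)C=C)O1 | intermediate
12 | (2S,3S)-2-[(2R,3R)-3-ethenyl-3-methyloxiran-2-yl]-5-oxooxolane-3-carboxylic acid | O=C1C[C@H](C(=O)O)[C@@H]([C@H]2O[C@]2(C)C=C)O1 | intermediate
13 | (4S,5S)-5-[(2R,3R)-3-ethenyl-3-methyloxiran-2-yl]-4-(1H-imidazol-1-ylcarbonyl)oxolan-2-one | O=C1C[C@H](C(=O)n2ccnc2)[C@@H]([C@H]3O[C@]3(C)C=C)O1 | intermediate
14 | (2S,3S)-2-[(2R,3R)-3-ethenyl-3-methyloxiran-2-yl]-N-methoxy-N-methyl-5-oxooxolane-3-carboxamide | O=C1C[C@H](C(=O)N(C)OC)[C@@H]([C@H]2O[C@]2(C)C=C)O1 | intermediate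
15 | (4S,5S)-5-[(2R,3R)-3-ethenyl-3-methyloxiran-2-yl]-4-(3-methylbut-2-enoyl)oxolan-2-one | O=C1C[C@H](C(=O)C=C(C)C)[C@@H]([C@H]2O[C@]2(C)C=C)O1 | intermediate
16 | (4R,5S)-5-[(2R,3R)-3-ethenyl-3-methyloxiran-2-yl]-4-[(1R)-1-hydroxy-3-methylbut-2-en-1-yl]oxolan-2-one | O=C1C[C@H]([C@H](O)C=C(C)C)[C@@H]([C@H]2O[C@]2(C)C=C)O1 | intermediate
17 | angelic acid, (2Z)-2-methylbut-2-enoic acid | C/C=C(/C)C(=O)O | starting material
18 | (2Z)-2-methylbut-2-en-1-ol | C/C=C(/C)CO | intermediate
19 | [(2R,3S)-2,3-dimethyloxiran-2-yl]methanol | OC[C@@]1(C)O[C@H]1C | intermediate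
20 | (2S,3S)-2,3-dimethyloxirane-2-carbaldehyde | O=C[C@@]1(C)O[C@H]1C | intermediate
21 | (2S,3S)-2,3-dimethyloxirane-2-carboxylic acid | OC(=O)[C@@]1(C)O[C@H]1C | intermediate
22 | (2S,3S)-2,3-dimethyloxirane-2-carboxylic 2,4,6-trichlorobenzoic anhydride | O=C(OC(=O)c1c(Cl)cc(Cl)cc1Cl)[C@@]1(C)O[C@H]1C | intermediate
23 | (1R)-1-[(2S,3R)-2-[(2R,3R)-3-ethenyl-3-methyloxiran-2-yl]-5-oxooxolan-3-yl]-3-methylbut-2-en-1-yl (2S,3S)-2,3-dimethyloxirane-2-carboxylate | O=C1C[C@H]([C@H](OC(=O)[C@@]3(C)O[C@H]3C)C=C(C)C)[C@@H]([C@H]2O[C@]2(C)C=C)O1 | intermediate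
24 | (1R)-1-[(2S,3R,4R)-4-[(dimethylamino)methyl]-2-[(2R,3R)-3-ethenyl-3-methyloxiran-2-yl]-5-oxooxolan-3-yl]-3-methylbut-2-en-1-yl (2S,3S)-2,3-dimethyloxirane-2-carboxylate | O=C1[C@@H](CN(C)C)[C@H]([C@H](OC(=O)[C@@]3(C)O[C@H]3C)C=C(C)C)[C@@H]([C@H]2O[C@]2(C)C=C)O1 | intermediate
25 | N-methyl iodide of 24, {[(3R,4R,5S)-4-[(1R)-1-{[(2S,3S)-2,3-dimethyloxirane-2-carbonyl]oxy}-3-methylbut-2-en-1-yl]-5-[(2R,3R)-3-ethenyl-3-methyloxiran-2-yl]-2-oxooxolan-3-yl]methyl}trimethylazanium iodide | O=C1[C@@H](C[N+](C)(C)C)[C@H]([C@H](OC(=O)[C@@]3(C)O[C@H]3C)C=C(C)C)[C@@H]([C@H]2O[C@]2(C)C=C)O1.[I-] | intermediate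
26 | (1R)-1-[(2S,3R)-2-[(2R,3R)-3-ethenyl-3-methyloxiran-2-yl]-4-methylidene-5-oxooxolan-3-yl]-3-methylbut-2-en-1-yl (2S,3S)-2,3-dimethyloxirane-2-carboxylate | O=C1C(=C)[C@H]([C@H](OC(=O)[C@@]3(C)O[C@H]3C)C=C(C)C)[C@@H]([C@H]2O[C@]2(C)C=C)O1 | intermediate
27 | (1S)-1-[(2S,3S)-2-[(2R,3R)-3-ethenyl-3-methyloxiran-2-yl]-4-methylidene-5-oxooxolan-3-yl]-2-oxoethyl (2S,3S)-2,3-dimethyloxirane-2-carboxylate | O=C1C(=C)[C@H]([C@H](OC(=O)[C@@]3(C)O[C@H]3C)C=O)[C@@H]([C@H]2O[C@]2(C)C=C)O1 | intermediate
28 | methyl (triphenyl-λ5-phosphanylidene)acetate | COC(=O)C=P(c1ccccc1)(c1ccccc1)c1ccccc1 | starting material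
29 | acrolein (prop-2-enal) | C=CC=O | starting material
30 | methyl iodo(triphenyl-λ5-phosphanylidene)acetate | COC(=O)C(I)=P(c1ccccc1)(c1ccccc1)c1ccccc1 | intermediate
31 | methyl (2Z)-2-iodopenta-2,4-dienoate | COC(=O)/C(I)=C/C=C | intermediate
32 | methyl (2E)-2-[(1S,2S)-2-{[(2S,3S)-2,3-dimethyloxirane-2-carbonyl]oxy}-2-[(2S,3R)-2-[(2R,3R)-3-ethenyl-3-methyloxiran-2-yl]-4-methylidene-5-oxooxolan-3-yl]-1-hydroxyethyl]penta-2,4-dienoate | C=C1C(=O)O[C@H]([C@H]3O[C@]3(C)C=C)[C@H]1[C@H](OC(=O)[C@@]1(C)O[C@H]1C)[C@@H](O)/C(C(=O)OC)=C\C=C | intermediate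
33 | methyl (2E)-2-[(1S,2S)-1-(acetyloxy)-2-{[(2S,3S)-2,3-dimethyloxirane-2-carbonyl]oxy}-2-[(2S,3R)-2-[(2R,3R)-3-ethenyl-3-methyloxiran-2-yl]-4-methylidene-5-oxooxolan-3-yl]ethyl]penta-2,4-dienoate | C=C1C(=O)O[C@H]([C@H]3O[C@]3(C)C=C)[C@H]1[C@H](OC(=O)[C@@]1(C)O[C@H]1C)[C@@H](OC(C)=O)/C(C(=O)OC)=C\C=C | intermediate
34 | methyl (1(10)E,2Z,4R,5R,6S,7R,8S,9S)-9-acetoxy-8-{[(2S,3S)-2,3-dimethyloxirane-2-carbonyl]oxy}-4,5-epoxygermacra-1(10),2,11(13)-trien-12,6-olid-14-oate | C=C1C(=O)O[C@H]2[C@H]1[C@H](OC(=O)[C@@]1(C)O[C@H]1C)[C@@H](OC(C)=O)/C(C(=O)OC)=C\C=C/[C@@]1(C)O[C@H]21 | intermediate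
35 | methyl (1(10)E,2R,3R,4S,5R,6S,7R,8S,9S)-9-acetoxy-8-{[(2S,3S)-2,3-dimethyloxirane-2-carbonyl]oxy}-2,3:4,5-diepoxygermacra-1(10),11(13)-dien-12,6-olid-14-oate (CNP0077535.2) | C=C1C(=O)O[C@H]2[C@H]1[C@H](OC(=O)[C@@]1(C)O[C@H]1C)[C@@H](OC(C)=O)/C(C(=O)OC)=C\[C@H]1O[C@H]1[C@@]1(C)O[C@H]21 | target

## Step count and least certain steps

Total: 21 steps. Longest linear sequence: 16 steps (steps 1–4, 6–10, 14–16, 18–21).

Step 20 (key step). The likely failures are cross-metathesis oligomerisation at the dienoate terminus and sequestration of the catalyst as an ester-conjugated vinylcarbene. A further one is closure of a carbene sitting on C2 onto the C11=C13 methylene (a seven-membered ring) in place of the hindered vinyl epoxide. Fallback, from 33 back to 34: conjugate addition of dimethylamine to the lactone methylene gives the 13-dimethylamino adduct F1, which has no competing olefin. F1 is cyclised with the same ruthenium carbene in the presence of one equivalent of camphorsulfonic acid, which keeps the amine protonated, and gives the ten-membered amine F2. Methyl iodide converts F2 into the trimethylammonium iodide F3, and aqueous NaHCO3 eliminates trimethylamine to give 34.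

Step 18. The coupling may show poor facial selectivity, because ligand control works against the substrate bias of the α-acyloxy aldehyde. The olefin geometry may also be lost if the α-ester alkenylchromium equilibrates through an oxygen-bound enolate form. Fallback, from 31 and 27 back to 33:
- Ester 31 is reduced with i-Bu2AlH to (2Z)-2-iodopenta-2,4-dien-1-ol F4 and silylated to its tert-butyldimethylsilyl ether F5, an alkenyl iodide that cannot form an enolate.
- Ligand-free CrCl2/NiCl2 coupling of F5 with 27 gives the C9 carbinol F6 as an epimer mixture, and Dess–Martin oxidation gives the cross-conjugated dienone F7.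
- Reduction of F7 with (S)-2-methyl-CBS-oxazaborolidine and catecholborane sets C9 by reagent control and gives the 9S alcohol F8.
- Acetylation gives F9, buffered fluoride removes the silyl group to give the primary allylic alcohol F10, MnO2 gives the dienal F11, and NaClO2 gives the acid F12, which Me3SiCHN2 methylates to 33.

Step 10. Hydride may add with insufficient facial selectivity, or in conjugate fashion. Fallback, from 15 back to 23: the 8-epimeric carbinol F13 that forms beside 16 is esterified with acid 21 under Mitsunobu conditions (PPh3, diisopropyl azodicarboxylate) with inversion at C8. Both epimers then converge on 23, 16 by the Yamaguchi route with retention and F13 by inversion.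

Step 6. Double diastereoselection with the chiral epoxy aldehyde may be mismatched, and the boron Lewis acid may open the tertiary vinyl epoxide. Fallback, from 3 back to 9 and so to 10: MnO2 oxidises 3 to (2E)-3-methylpenta-2,4-dienal F14, an aldehyde with no stereocentre and no epoxide. The same boron aldol with 8 gives the allylic alcohol F15 under pure reagent control. Buffered m-chloroperoxybenzoic acid then epoxidises the C4=C5 bond of F15 on the face directed by the free C6 hydroxyl (A(1,3) strain with the cis methyl group, threo product), which gives 9.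

Step 21. Oxygen may be delivered to the wrong face of C2=C3, or the lactone methylene may be over-oxidised. Fallback, from 34 back to 35: N-bromosuccinimide in wet THF gives the trans bromohydrin F16, with bromine on the exposed face and water entering from the other face. K2CO3 closes F16 to 35, so the oxygen ends on the face opposite to the one a direct oxygen donor attacks.

## Further compounds

F1 | step 20 | dimethylamine adduct of 33, methyl (2E)-2-[(1S,2S)-1-(acetyloxy)-2-{[(2S,3S)-2,3-dimethyloxirane-2-carbonyl]oxy}-2-[(2S,3R,4R)-4-[(dimethylamino)methyl]-2-[(2R,3R)-3-ethenyl-3-methyloxiran-2-yl]-5-oxooxolan-3-yl]ethyl]penta-2,4-dienoate | CN(C)C[C@@H]1C(=O)O[C@H]([C@H]3O[C@]3(C)C=C)[C@H]1[C@H](OC(=O)[C@@]1(C)O[C@H]1C)[C@@H](OC(C)=O)/C(C(=O)OC)=C\C=C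
F2 | step 20 | 11,13-dihydro-13-(dimethylamino) derivative of 34 | CN(C)C[C@@H]1C(=O)O[C@H]2[C@H]1[C@H](OC(=O)[C@@]1(C)O[C@H]1C)[C@@H](OC(C)=O)/C(C(=O)OC)=C\C=C/[C@@]1(C)O[C@H]21
F3 | step 20 | trimethylammonium iodide of F2 | C[N+](C)(C)C[C@@H]1C(=O)O[C@H]2[C@H]1[C@H](OC(=O)[C@@]1(C)O[C@H]1C)[C@@H](OC(C)=O)/C(C(=O)OC)=C\C=C/[C@@]1(C)O[C@H]21.[I-]
F4 | step 18 | (2Z)-2-iodopenta-2,4-dien-1-ol | OC/C(I)=C/C=C
F5 | step 18 | tert-butyl{[(2Z)-2-iodopenta-2,4-dien-1-yl]oxy}dimethylsilane | CC(C)(C)[Si](C)(C)OC/C(I)=C/C=C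
F6 | step 18 | C9 carbinol (both epimers) with C14 as tert-butyldimethylsilyl ether, otherwise as 32 | C=C1C(=O)O[C@H]([C@H]3O[C@]3(C)C=C)[C@H]1[C@H](OC(=O)[C@@]1(C)O[C@H]1C)C(O)/C(CO[Si](C)(C)C(C)(C)C)=C\C=C
F7 | step 18 | C9 ketone (dienone) with C14 silyl ether | C=C1C(=O)O[C@H]([C@H]3O[C@]3(C)C=C)[C@H]1[C@H](OC(=O)[C@@]1(C)O[C@H]1C)C(=O)/C(CO[Si](C)(C)C(C)(C)C)=C\C=C
F8 | step 18 | (9S)-carbinol with C14 silyl ether | C=C1C(=O)O[C@H]([C@H]3O[C@]3(C)C=C)[C@H]1[C@H](OC(=O)[C@@]1(C)O[C@H]1C)[C@@H](O)/C(CO[Si](C)(C)C(C)(C)C)=C\C=C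
F9 | step 18 | (9S)-acetate with C14 silyl ether | C=C1C(=O)O[C@H]([C@H]3O[C@]3(C)C=C)[C@H]1[C@H](OC(=O)[C@@]1(C)O[C@H]1C)[C@@H](OC(C)=O)/C(CO[Si](C)(C)C(C)(C)C)=C\C=C
F10 | step 18 | (9S)-acetate with free C14 allylic alcohol | C=C1C(=O)O[C@H]([C@H]3O[C@]3(C)C=C)[C@H]1[C@H](OC(=O)[C@@]1(C)O[C@H]1C)[C@@H](OC(C)=O)/C(CO)=C\C=C
F11 | step 18 | (9S)-acetate with C14 aldehyde (dienal) | C=C1C(=O)O[C@H]([C@H]3O[C@]3(C)C=C)[C@H]1[C@H](OC(=O)[C@@]1(C)O[C@H]1C)[C@@H](OC(C)=O)/C(C=O)=C\C=C
F12 | step 18 | (9S)-acetate with C14 carboxylic acid | C=C1C(=O)O[C@H]([C@H]3O[C@]3(C)C=C)[C@H]1[C@H](OC(=O)[C@@]1(C)O[C@H]1C)[C@@H](OC(C)=O)/C(C(=O)O)=C\C=C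
F13 | step 10 | 8-epimer of 16, (4R,5S)-5-[(2R,3R)-3-ethenyl-3-methyloxiran-2-yl]-4-[(1S)-1-hydroxy-3-methylbut-2-en-1-yl]oxolan-2-one | O=C1C[C@H]([C@@H](O)C=C(C)C)[C@@H]([C@H]2O[C@]2(C)C=C)O1
F14 | step 6 | (2E)-3-methylpenta-2,4-dienal | O=C/C=C(\C)C=C
F15 | step 6 | methyl (3S,4R,5E)-3-{[(4S)-4-benzyl-2-oxo-1,3-oxazolidin-3-yl]carbonyl}-4-hydroxy-6-methylocta-5,7-dienoate | O=C(N1[C@@H](Cc2ccccc2)COC1=O)[C@@H](CC(=O)OC)[C@H](O)/C=C(\C)C=C
F16 | step 21 | trans-3-bromo-2-hydroxy derivative of 34 (bromohydrin) | C=C1C(=O)O[C@H]2[C@H]1[C@H](OC(=O)[C@@]1(C)O[C@H]1C)[C@@H](OC(C)=O)/C(C(=O)OC)=C\[C@@H](O)[C@H](Br)[C@@]1(C)O[C@H]21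
A1 | alternative 1 | methyl 9-oxo-8-[(4-methoxybenzyl)oxy]-6-(triethylsilyloxy)-12-(tert-butyldimethylsilyloxy)germacra-1(10),2,4,11(13)-tetraen-14-oate (ring-cis C1=C10 and C2=C3, trans C4=C5) | O=C1/C(C(=O)OC)=C\C=C/C(C)=C/[C@@H](O[Si](CC)(CC)CC)[C@H](C(=C)CO[Si](C)(C)C(C)(C)C)[C@@H]1OCc1ccc(OC)cc1
A2 | alternative 2 | 2,9-epidioxy-4,5-epoxy-3-(triethylsilyloxy)-8-(epoxyangeloyloxy)germacra-1(10),11(13)-dien-12,6-olid-14-oic acid methyl ester | C=C1C(=O)O[C@H]2[C@H]1[C@H](OC(=O)[C@@]1(C)O[C@H]1C)[C@H]3OO[C@H](C=C3C(=O)OC)[C@H](O[Si](CC)(CC)CC)[C@@]1(C)O[C@H]21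
A3 | alternative 3 | methyl 9-acetoxy-8-(tert-butyldimethylsilyloxy)germacra-1(10),2,4,11(13)-tetraen-12,6-olid-14-oate (ring-cis C1=C10 and C2=C3, trans C4=C5) | C=C1C(=O)O[C@@H]2/C=C(C)/C=C\C=C(C(=O)OC)/[C@H](OC(C)=O)[C@@H](O[Si](C)(C)C(C)(C)C)[C@@H]12
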